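## The problem

Compound 26 is a stilbenoid trimer made of two trans-2,3-diaryl-2,3-dihydrobenzofurans. Ring A (benzene) is fused to ring B (O1, C2, C3) and carries a hydroxyl at C4, a 3,5-dihydroxyphenyl group on C3 and an (E)-4-hydroxystyryl arm on C6. C2 is bonded to C7' of ring C, whose fused ring D (O1', C2', C3') bears a 2,4-dihydroxyphenyl group on C2' and a second 3,5-dihydroxyphenyl group on C3'. All four stereocentres are R. Inside each dihydrofuran the trans arrangement is the thermodynamic one, so C3 can hold C2 and C3' can hold C2', but the two pairs are insulated by ring C and neither can direct the other; absolute control has to be supplied twice. The benzylic C2–O1 and C2'–O1' bonds sit on carbons that carry 2,4-dioxygenated aryl rings and ionise easily under acid, C3 and C3' are doubly benzylic, the stilbene does not survive hydrogenation, and nine free phenols invite oxidation, so the phenols travel as methyl ethers and are freed last. Ring C is the crux: it has four contiguous substituents (OH on C4', C3' on C3a', O1' on C7a', C2 on C7'), and a carbon cannot be placed on C7' by electrophilic substitution because three other resorcinol-type rings compete. The run C3a'(C3')–C7a'(O1')–C7'(C) is, however, exactly what results when an oxygen tethered through C3'–C2' adds to an aryne spanning C7a'/C7' and the carbanion left on C7' takes a one-carbon electrophile, so ring D closure and the introduction of the future C2 can be one operation.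

## Retrosynthesis

**26 from 25.** The nine O–CH3 bonds are cut last. Methyl ethers are chosen because they are the phenol protection that is inert to a lithium amide and to palladium, acid and hydride along the way; benzyl ethers would risk Wittig rearrangement in the key step and hydrogenolysis would touch the stilbene. The forward reaction must cleave nine ethers without changing C2/C3 or C2'/C3'.

**25 from 16 and 22.** Ring B is opened at C2–C3 and O1–C2. This cut divides the molecule into two halves of similar size and gives each carbon the polarity it stabilises best: C2 becomes the benzylide carbon of sulfonium salt 16 (reactive form 24), C3 the methide carbon of the ortho-quinone methide 23 released from sulfone 22. The neighbouring cut at C2–C7' would join two crowded centres with no natural polarity. The forward (4+1) annulation has to give the trans ring and the R,R sense relative to ring D; the C2-symmetric sulfide 15 built into 16 is there for the second task.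

**22 from 21, 19, 20, 17 and 18.** Sulfone 22 comes from benzhydrol 21 by exchange of hydroxyl for sulfinate. 21 is the adduct of Grignard reagent 20 with salicylaldehyde 19, and 19 is the Heck product of bromide 17 and styrene 18. Putting the styryl arm on the small fragment avoids a late coupling, and starting from a salicylaldehyde fixes the methide carbon between the two ring A oxygens, which a Friedel–Crafts route to 22 would not guarantee.

**16 from 12 and 15; 12 from 11; 15 from 14 and 13.** The benzylic C–S bond of 16 is cut to alcohol 12 and sulfide 15. 12 is the reduction product of aldehyde 11, and 15 comes from diol 13 through dimesylate 14 by double inversion.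

**11 from 7 and 8 (key disconnection).** The C7a'–O1' bond of ring D and the C7'–CHO bond are cut together. The precursor is the acyclic fluoro alcohol 7 plus formamide 8: no ring D, and ring C reduced to a fluoroanisole unit. Closing ring D by a conventional C–O coupling would leave C7' to be functionalised afterwards with no selective method, and building ring C de novo (Alternative 1) costs many steps. The forward reaction asks for metalation only next to fluorine, for an aryl anion that lives until the electrophile arrives, and for C2' and C3' to stay untouched.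

**7 from 6.** The carbinol C–H bond is cut. Racemic ketone 6 has a labile α-centre, so one asymmetric transfer hydrogenation with dynamic kinetic resolution can set C2' and C3' together; setting the diarylmethine centre on its own has no comparably short solution.

**6 from 4 and 5; 4 from 1 and 2.** The C3'–C3a' bond is cut by α-arylation logic to deoxybenzoin 4 and bromide 5, which already holds fluorine and methoxy on either side of the coupling site. 4 is the Friedel–Crafts product of arene 1 and acid 2 (through mixed anhydride 3).

## Roads not taken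

**Alternative 1:** Ring C itself is dissected at C7a'–C3a', C4'–C5' and C7a'–C7'. This leads back to an unsaturated diazo ketone hung on C2 of a finished, enantiopure ring A/B unit (A1) and a triisopropylsiloxyalkyne that carries the C3'/C2' chain with both aryl groups (A2).

- Forward step: irradiation of A1 would trigger a Wolff rearrangement to a vinylketene, which adds A2 in a (2+2) step. 4π opening of the cyclobutenone, 6π closure and tautomerisation (Danheiser benzannulation) would give phenol A3, with the free hydroxyl on C7a' and the silyl ether on C4'.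
- Merits: the substitution pattern of ring C is written by the mechanism and not by directing effects, the two oxygens of ring C emerge differentiated, and the halves meet late.
- Weak points: all four stereocentres must be made beforehand in two separate sequences. In A1, C2 becomes an allylic centre γ to a carbonyl and can epimerise or lose its aryloxy group. A2 is a sensitive ynol ether with a propargylic, benzylic stereocentre, and its crowded alkyne must enter a ketene cycloaddition. After A3, ring D still has to be closed by ionisation at C2', and the styryl arm and the deprotections follow.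
- Comparison: it is better than the chosen plan in one respect, since no stereocentre is created after the fragments are joined and no selective aryl metalation is needed. The chosen plan sets against this a purchasable ring C, ring D closure and C2 introduction in one flask, and roughly half the step count.

**Alternative 2:** Ring A is made last. Cutting C3a–C7a, C4–C5 and C6–C7 gives diyne A4, in which O1 carries an ethynyl group and C3 an alkynyl boronate, and enyne A5.

- Forward step: a cationic catalyst from [Rh(cod)2]BF4 and BINAP (monovalent rhodium) would couple the two alkynes of A4 to a rhodacyclopentadiene, which closes ring B, and insert the alkyne of A5 to close ring A. The result is boronate A6, to be oxidised at C4 and demethylated.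
- Merits: two rings and the styryl arm arrive in one atom-economic step, and C2 and C3 are fixed in an acyclic precursor, so the union creates no stereocentre.
- Weak points: A4 is an ethynyl ether of a secondary benzylic alcohol that carries all of rings C and D; such ethers are prone to thermal loss of ketene and are made under strongly basic conditions next to the propargylic, benzylic C3–H. The insertion of the unsymmetrical terminal alkyne A5 must place the styryl group on C6 and not on C5, next to a hindered boronate, and A5 can also oligomerise or react through its alkene. A regiochemical miss would come at the last C–C bond-forming step with every stereocentre on board.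
- Comparison: it is the shortest endgame on paper and is superior in that it avoids a late stereo-defining step. The chosen plan answers with steps whose regiochemistry is fixed by the substrates (fluorine for ring C, a salicylaldehyde for ring A) and with a chiral sulfide for the one late stereochemical question.

**Alternative 3:** The cut is the one used here for ring B: C2–C3 and O1–C2, giving a ring A ortho-quinone methide precursor and a ring C benzylic sulfonium salt, with Cs2CO3 releasing both reactive partners to give the nona-O-methyl ether A7 (the same compound as 25).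

- Merits: it is convergent, the trans ring follows from the mechanism, and the partners are the same two fragments that step 12 of the chosen route joins (16 and 22).
- Weak points: as a strategy it places all the weight on the union and leaves open how the ring C/D fragment with a carbon on C7' is obtained. It shares the facial-selectivity question of the chosen endgame.
- Comparison: in convergence and in the final bond construction the two plans are equal. Making ring D by a second annulation of the same kind would even use fewer reaction types. The chosen plan adds the regiochemically unambiguous origin of aldehyde 11 (ring D and the C7' carbon from acyclic alcohol 7 in one step) and a catalytic source of the C2'/C3' configuration.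

Key step: step 4

Assumption: compounds 5, 13, 17 and the Grignard solution 20 are treated as purchasable; locants follow benzofuran numbering, unprimed for rings A/B and primed for rings C/D.

## Route

Step 1
Reactants: 1 1,3-dimethoxybenzene; 2 2-(3,5-dimethoxyphenyl)acetic acid
Product: 4 1-(2,4-dimethoxyphenyl)-2-(3,5-dimethoxyphenyl)ethan-1-one, via mixed trifluoroacetic anhydride 3 (not isolated)
Conditions: TFAA, H3PO4 (cat.), 1 in excess, MeCN, 0 °C → rt
Reagents that add atoms: none
Why: Friedel–Crafts acylation through the mixed anhydride 3; the excess of 1 is attacked at C4 (para to one methoxy group, ortho to the other), which should outrun self-acylation of the 3,5-dimethoxyphenyl ring of 2.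

Step 2
Reactants: 4 1-(2,4-dimethoxyphenyl)-2-(3,5-dimethoxyphenyl)ethan-1-one; 5 2-bromo-1-fluoro-3-methoxybenzene
Product: 6 racemic 1-(2,4-dimethoxyphenyl)-2-(3,5-dimethoxyphenyl)-2-(2-fluoro-6-methoxyphenyl)ethan-1-one
Conditions: Pd(OAc)2 (5 mol %), XPhos (10 mol %), K3PO4, toluene, 100 °C
Reagents that add atoms: none
Why: Palladium-catalysed ketone α-arylation of a deoxybenzoin, a known route to 1,2,2-triarylethanones; the bulky biarylphosphine serves the di-ortho-substituted bromide, K3PO4 is enough for the acidic benzylic ketone and leaves the aryl fluoride alone, and the new centre is deliberately formed racemic.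

Step 3
Reactants: 6 racemic 1-(2,4-dimethoxyphenyl)-2-(3,5-dimethoxyphenyl)-2-(2-fluoro-6-methoxyphenyl)ethan-1-one
Product: 7 (1R,2R)-1-(2,4-dimethoxyphenyl)-2-(3,5-dimethoxyphenyl)-2-(2-fluoro-6-methoxyphenyl)ethan-1-ol
Conditions: RuCl(p-cymene)[(R,R)-TsDPEN] (2 mol %), HCO2H, DBU, DMF, 40 °C
Reagents that add atoms: none
Why: Noyori–Ikariya asymmetric transfer hydrogenation with dynamic kinetic resolution: DBU racemises the acidic α,α-diaryl centre through the enolate while the (R,R) catalyst delivers hydride to the carbonyl face that gives 1R (ketone aryl group edge-on to the cymene ligand); the 2R ketone is the matched Felkin–Anh substrate (hydride anti to the di-ortho-substituted fluoroaryl group) and should be drained to the (1R,2R) alcohol.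

Step 4
Reactants: 7 (1R,2R)-1-(2,4-dimethoxyphenyl)-2-(3,5-dimethoxyphenyl)-2-(2-fluoro-6-methoxyphenyl)ethan-1-ol; 8 N,N-dimethylformamide
Product: 11 (2R,3R)-2-(2,4-dimethoxyphenyl)-3-(3,5-dimethoxyphenyl)-4-methoxy-2,3-dihydro-1-benzofuran-7-carbaldehyde, via aryne lithium alkoxide 9 (not isolated), via C7' aryl-lithium 10 (not isolated)
Conditions: LiTMP (2.5 equiv), THF, −78 → −30 °C; then 8, −78 °C → rt; H2O
Reagents that add atoms: none
Why: LiTMP first forms the lithium alkoxide and then removes the only hydrogen ortho to fluorine on ring C; on warming, the ortho-fluoro aryl-lithium loses LiF to give aryne 9. The tethered alkoxide adds to the aryne carbon that carried fluorine, a 5-exo-dig closure that makes the C7a'–O1' bond and ring D; attack at the distal aryne carbon would need a bridged ring and is excluded. The carbanion is thereby left on C7' (10), next to O1', and DMF added cold formylates it (C7'–CHO bond). The closest known reaction type is the intramolecular capture of arynes, generated from aryl fluorides with lithium amides, by tethered alkoxides with electrophilic quench of the new aryl-lithium. No stereocentre is formed and no bond to C2' or C3' is made or broken, so the (1R,2R) alcohol maps onto the trans (2R,3R) ring with retention. The step needs site-selective metalation: fluorine is the strongest acidifying group toward a hindered amide, and only this lithiation is drained irreversibly by LiF loss, whereas metalation between two methoxy groups is reversible and is kept down by the small excess of base and the low temperature. Deprotonation of the doubly benzylic C3'–H is disfavoured by the adjacent alkoxide, and the cold DMF quench is meant to come before tetramethylpiperidine can return a proton to C7'.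

Step 5
Reactants: 11 (2R,3R)-2-(2,4-dimethoxyphenyl)-3-(3,5-dimethoxyphenyl)-4-methoxy-2,3-dihydro-1-benzofuran-7-carbaldehyde
Product: 12 [(2R,3R)-2-(2,4-dimethoxyphenyl)-3-(3,5-dimethoxyphenyl)-4-methoxy-2,3-dihydro-1-benzofuran-7-yl]methanol
Conditions: NaBH4, MeOH–THF, 0 °C
Reagents that add atoms: none
Why: Borohydride reduction of an aryl aldehyde; nothing else in 11 is reducible and the stereocentres are not involved.

Step 6
Reactants: 13 (2S,5S)-hexane-2,5-diol
Product: 14 (2S,5S)-hexane-2,5-diyl dimethanesulfonate
Conditions: MsCl, Et3N, CH2Cl2, 0 °C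
Reagents that add atoms: methanesulfonyl chloride, CS(=O)(=O)Cl
Why: Standard mesylation of a secondary diol, with retention at both carbinol carbons.

Step 7
Reactants: 14 (2S,5S)-hexane-2,5-diyl dimethanesulfonate
Product: 15 (2R,5R)-2,5-dimethylthiolane
Conditions: Na2S·9H2O, DMSO, rt
Reagents that add atoms: sodium sulfide (Na2S), [Na+].[Na+].[S-2]
Why: Double SN2 displacement by sulfide, each with inversion, turns the (2S,5S) dimesylate into the C2-symmetric (2R,5R) thiolane; this is the known preparation of this chiral sulfide.

Step 8
Reactants: 12 [(2R,3R)-2-(2,4-dimethoxyphenyl)-3-(3,5-dimethoxyphenyl)-4-methoxy-2,3-dihydro-1-benzofuran-7-yl]methanol; 15 (2R,5R)-2,5-dimethylthiolane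
Product: 16 (2R,5R)-1-{[(2R,3R)-2-(2,4-dimethoxyphenyl)-3-(3,5-dimethoxyphenyl)-4-methoxy-2,3-dihydro-1-benzofuran-7-yl]methyl}-2,5-dimethylthiolan-1-ium tetrafluoroborate
Conditions: 15 (2 equiv), HBF4·OEt2, CH2Cl2, 0 °C → rt; Et2O precipitation
Reagents that add atoms: tetrafluoroboric acid (diethyl ether complex), [H+].F[B-](F)(F)F
Why: Acid-promoted substitution of an electron-rich benzylic alcohol by a sulfide, a known way to sulfonium salts: the 2,4-dialkoxybenzyl cation is captured by the excess of 15, and because the sulfide is C2-symmetric the sulfur is not stereogenic and one salt results.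

Step 9
Reactants: 17 4-bromo-2-hydroxy-6-methoxybenzaldehyde; 18 1-ethenyl-4-methoxybenzene
Product: 19 2-hydroxy-6-methoxy-4-[(E)-2-(4-methoxyphenyl)ethenyl]benzaldehyde
Conditions: Pd(OAc)2 (2 mol %), P(o-tol)3, Et3N, DMF, 100 °C
Reagents that add atoms: none
Why: Mizoroki–Heck reaction of an aryl bromide with a styrene under neutral (halide) conditions, which gives the β-arylated E-stilbene; the free salicylaldehyde is tolerated.

Step 10
Reactants: 19 2-hydroxy-6-methoxy-4-[(E)-2-(4-methoxyphenyl)ethenyl]benzaldehyde; 20 (3,5-dimethoxyphenyl)magnesium chloride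
Product: 21 racemic 2-[(3,5-dimethoxyphenyl)(hydroxy)methyl]-3-methoxy-5-[(E)-2-(4-methoxyphenyl)ethenyl]phenol
Conditions: 20 (2.5 equiv), THF, 0 °C → rt; H2O (pH 7)
Reagents that add atoms: none
Why: Grignard 1,2-addition to the aldehyde; the first equivalent is consumed by the phenol, the magnesium phenoxide then accepts the aryl group, and the new carbinol centre is racemic because it is erased in step 12.

Step 11
Reactants: 21 racemic 2-[(3,5-dimethoxyphenyl)(hydroxy)methyl]-3-methoxy-5-[(E)-2-(4-methoxyphenyl)ethenyl]phenol
Product: 22 racemic 2-[(3,5-dimethoxyphenyl)(4-methylbenzenesulfonyl)methyl]-3-methoxy-5-[(E)-2-(4-methoxyphenyl)ethenyl]phenol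
Conditions: p-TolSO2Na, HCO2H, CH2Cl2–H2O, rt
Reagents that add atoms: sodium 4-methylbenzenesulfinate, Cc1ccc(S(=O)[O-])cc1.[Na+]
Why: Acid-mediated ionisation of the ortho-hydroxybenzhydrol and S-alkylation of the sulfinate, the usual entry to 2-(arylsulfonylmethyl)phenols as storable ortho-quinone methide precursors.

Step 12
Reactants: 16 (2R,5R)-1-{[(2R,3R)-2-(2,4-dimethoxyphenyl)-3-(3,5-dimethoxyphenyl)-4-methoxy-2,3-dihydro-1-benzofuran-7-yl]methyl}-2,5-dimethylthiolan-1-ium tetrafluoroborate; 22 racemic 2-[(3,5-dimethoxyphenyl)(4-methylbenzenesulfonyl)methyl]-3-methoxy-5-[(E)-2-(4-methoxyphenyl)ethenyl]phenol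
Product: 25 (2R,3R)-2-[(2R,3R)-2-(2,4-dimethoxyphenyl)-3-(3,5-dimethoxyphenyl)-4-methoxy-2,3-dihydro-1-benzofuran-7-yl]-3-(3,5-dimethoxyphenyl)-4-methoxy-6-[(E)-2-(4-methoxyphenyl)ethenyl]-2,3-dihydro-1-benzofuran, via ring A ortho-quinone methide 23 (not isolated), via sulfonium ylide 24 (not isolated)
Conditions: Cs2CO3 (3 equiv), MeCN, 0 °C → rt
Reagents that add atoms: none
Why: Proposed new method: Cs2CO3 should release ortho-quinone methide 23 from 22 by E1cB loss of sulfinate and deprotonate 16 to benzylide 24; conjugate addition of the ylide carbon to the methide carbon (C2–C3) and 5-exo-tet displacement of the thiolane by the phenoxide with inversion (O1–C2) is the known (4+1) annulation of sulfonium ylides with ortho-quinone methides, which gives trans-2,3-dihydrobenzofurans, and the new element is that a C2-symmetric 2,5-dimethylthiolanium benzylide, whose ylide face is controlled in aldehyde epoxidation (the (2R,5R) sulfide gives (S,S)-epoxides, the spatial equivalent of 2R here), is asked to set C2 as R against the remote ring D centres, C3 following as R from the trans preference; any (2S,3S) adduct is a diastereomer and should be removable by chromatography.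

Step 13
Reactants: 25 (2R,3R)-2-[(2R,3R)-2-(2,4-dimethoxyphenyl)-3-(3,5-dimethoxyphenyl)-4-methoxy-2,3-dihydro-1-benzofuran-7-yl]-3-(3,5-dimethoxyphenyl)-4-methoxy-6-[(E)-2-(4-methoxyphenyl)ethenyl]-2,3-dihydro-1-benzofuran
Product: 26 (2R,3R)-2-[(2R,3R)-2-(2,4-dihydroxyphenyl)-3-(3,5-dihydroxyphenyl)-4-hydroxy-2,3-dihydro-1-benzofuran-7-yl]-3-(3,5-dihydroxyphenyl)-6-[(E)-2-(4-hydroxyphenyl)ethenyl]-2,3-dihydro-1-benzofuran-4-ol (CNP0217875.2)
Conditions: BBr3 (excess), CH2Cl2, −78 → 0 °C; MeOH, aq. NaHCO3
Reagents that add atoms: none
Why: BBr3 cleavage of aryl methyl ethers, the standard last step for permethylated stilbene oligomers; the stilbene is inert, and because both dihydrofurans are the thermodynamic trans isomers and C3/C3' are not touched, any reversible opening of the benzylic C–O bonds should reclose to the same configuration.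

## Compound list

1 | 1,3-dimethoxybenzene | COc1cccc(OC)c1 | starting material
2 | 2-(3,5-dimethoxyphenyl)acetic acid | COc1cc(CC(=O)O)cc(OC)c1 | starting material
3 | 2-(3,5-dimethoxyphenyl)acetic trifluoroacetic anhydride | COc1cc(CC(=O)OC(=O)C(F)(F)F)cc(OC)c1 | intermediate (not isolated)
4 | 1-(2,4-dimethoxyphenyl)-2-(3,5-dimethoxyphenyl)ethan-1-one | COc1ccc(C(=O)Cc2cc(OC)cc(OC)c2)c(OC)c1 | intermediate
5 | 2-bromo-1-fluoro-3-methoxybenzene | COc1cccc(F)c1Br | starting material
6 | racemic 1-(2,4-dimethoxyphenyl)-2-(3,5-dimethoxyphenyl)-2-(2-fluoro-6-methoxyphenyl)ethan-1-one | COc1ccc(C(=O)C(c2cc(OC)cc(OC)c2)c2c(F)cccc2OC)c(OC)c1 | intermediate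
7 | (1R,2R)-1-(2,4-dimethoxyphenyl)-2-(3,5-dimethoxyphenyl)-2-(2-fluoro-6-methoxyphenyl)ethan-1-ol | O[C@@H](c1ccc(OC)cc1OC)[C@@H](c1c(F)cccc1OC)c1cc(OC)cc(OC)c1 | intermediate
8 | N,N-dimethylformamide | CN(C)C=O | starting material
9 | lithium (1R,2R)-1-(2,4-dimethoxyphenyl)-2-(3,5-dimethoxyphenyl)-2-(6-methoxy-2,3-didehydrophenyl)ethan-1-olate (aryne) | [Li]O[C@@H](c1ccc(OC)cc1OC)[C@@H](C1=C(OC)C=CC#C1)c1cc(OC)cc(OC)c1 | intermediate (not isolated)
10 | [(2R,3R)-2-(2,4-dimethoxyphenyl)-3-(3,5-dimethoxyphenyl)-4-methoxy-2,3-dihydro-1-benzofuran-7-yl]lithium | [Li]c1ccc(OC)c2c1O[C@@H](c1ccc(OC)cc1OC)[C@@H]2c1cc(OC)cc(OC)c1 | intermediate (not isolated)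
11 | (2R,3R)-2-(2,4-dimethoxyphenyl)-3-(3,5-dimethoxyphenyl)-4-methoxy-2,3-dihydro-1-benzofuran-7-carbaldehyde (trans) | O=Cc1ccc(OC)c2c1O[C@@H](c1ccc(OC)cc1OC)[C@@H]2c1cc(OC)cc(OC)c1 | intermediate
12 | [(2R,3R)-2-(2,4-dimethoxyphenyl)-3-(3,5-dimethoxyphenyl)-4-methoxy-2,3-dihydro-1-benzofuran-7-yl]methanol | OCc1ccc(OC)c2c1O[C@@H](c1ccc(OC)cc1OC)[C@@H]2c1cc(OC)cc(OC)c1 | intermediate
13 | (2S,5S)-hexane-2,5-diol | C[C@H](O)CC[C@H](C)O | starting material
14 | (2S,5S)-hexane-2,5-diyl dimethanesulfonate | C[C@H](OS(C)(=O)=O)CC[C@H](C)OS(C)(=O)=O | intermediate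
15 | (2R,5R)-2,5-dimethylthiolane | C[C@@H]1CC[C@@H](C)S1 | intermediate
16 | (2R,5R)-1-{[(2R,3R)-2-(2,4-dimethoxyphenyl)-3-(3,5-dimethoxyphenyl)-4-methoxy-2,3-dihydro-1-benzofuran-7-yl]methyl}-2,5-dimethylthiolan-1-ium tetrafluoroborate | C[C@@H]1CC[C@@H](C)[S+]1Cc1ccc(OC)c2c1O[C@@H](c1ccc(OC)cc1OC)[C@@H]2c1cc(OC)cc(OC)c1.F[B-](F)(F)F | intermediate
17 | 4-bromo-2-hydroxy-6-methoxybenzaldehyde | COc1cc(Br)cc(O)c1C=O | starting material
18 | 1-ethenyl-4-methoxybenzene | C=Cc1ccc(OC)cc1 | starting material
19 | 2-hydroxy-6-methoxy-4-[(E)-2-(4-methoxyphenyl)ethenyl]benzaldehyde | COc1ccc(/C=C/c2cc(O)c(C=O)c(OC)c2)cc1 | intermediate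
20 | (3,5-dimethoxyphenyl)magnesium chloride | COc1cc(OC)cc([Mg]Cl)c1 | starting material
21 | racemic 2-[(3,5-dimethoxyphenyl)(hydroxy)methyl]-3-methoxy-5-[(E)-2-(4-methoxyphenyl)ethenyl]phenol | COc1ccc(/C=C/c2cc(O)c(C(O)c3cc(OC)cc(OC)c3)c(OC)c2)cc1 | intermediate
22 | racemic 2-[(3,5-dimethoxyphenyl)(4-methylbenzenesulfonyl)methyl]-3-methoxy-5-[(E)-2-(4-methoxyphenyl)ethenyl]phenol | COc1ccc(/C=C/c2cc(O)c(C(c3cc(OC)cc(OC)c3)S(=O)(=O)c3ccc(C)cc3)c(OC)c2)cc1 | intermediate
23 | 6-[(3,5-dimethoxyphenyl)methylidene]-5-methoxy-3-[(E)-2-(4-methoxyphenyl)ethenyl]cyclohexa-2,4-dien-1-one (ring A ortho-quinone methide) | O=C1C=C(/C=C/c2ccc(OC)cc2)C=C(OC)C1=Cc1cc(OC)cc(OC)c1 | intermediate (not isolated)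
24 | sulfonium benzylide derived from 16 by loss of a proton at the C7' methylene | C[C@@H]1CC[C@@H](C)[S+]1[CH-]c1ccc(OC)c2c1O[C@@H](c1ccc(OC)cc1OC)[C@@H]2c1cc(OC)cc(OC)c1 | intermediate (not isolated)
25 | nona-O-methyl ether of the target, (2R,3R,2'R,3'R) | COc1ccc(/C=C/c2cc(OC)c3c(c2)O[C@@H](c2ccc(OC)c4c2O[C@@H](c2ccc(OC)cc2OC)[C@@H]4c2cc(OC)cc(OC)c2)[C@@H]3c2cc(OC)cc(OC)c2)cc1 | intermediate
26 | CNP0217875.2, (2R,3R,2'R,3'R) | Oc1ccc(/C=C/c2cc(O)c3c(c2)O[C@@H](c2ccc(O)c4c2O[C@@H](c2ccc(O)cc2O)[C@@H]4c2cc(O)cc(O)c2)[C@@H]3c2cc(O)cc(O)c2)cc1 | target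

## Step count and risks

Total step count: 13. Longest linear sequence: 8 (steps 1, 2, 3, 4, 5, 8, 12, 13).

**Step 12 (proposed new method).** The C–C bond is formed between two hindered carbons. The chiral sulfonium group may discriminate the ylide faces poorly, and the electron-rich benzylic sulfonium may close ring B through an ionised intermediate in which the memory of the ylide face is lost. Slow ylide formation would also let the ortho-quinone methide dimerise. The fallback gives up reagent control and uses the annulation in its established form. It sets out from 12: tetrahydrothiophene and HBF4·OEt2 give 1-{[(2R,3R)-2-(2,4-dimethoxyphenyl)-3-(3,5-dimethoxyphenyl)-4-methoxy-2,3-dihydro-1-benzofuran-7-yl]methyl}thiolan-1-ium tetrafluoroborate F1. With 22 and Cs2CO3 this should give both trans adducts, 25 and its (2S,3S,2'R,3'R) diastereomer F2. Because ring D is already enantiopure these are diastereomers and are separated by chromatography; the route is rejoined at 25.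

**Step 4 (key step).** Tetramethylpiperidine may return a proton to C7' before the formylation, or reversible metalation between methoxy groups may be caught by DMF, so that the aldehyde is lost or misplaced. The fallback separates metalation from ring closure and replaces aryne capture by nucleophilic aromatic substitution. It sets out from 7: LiTMP at −78 °C, where the ortho-fluoro aryl-lithium does not yet eliminate, followed by DMF at −78 °C, gives 3-[(1R,2R)-2-(2,4-dimethoxyphenyl)-1-(3,5-dimethoxyphenyl)-2-hydroxyethyl]-2-fluoro-4-methoxybenzaldehyde F3. Its fluorine is now activated by the ortho formyl group, and K2CO3 in DMF at 60 °C should close ring D by intramolecular displacement, arriving at 11.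

**Step 3.** The catalyst may turn over slowly on the hindered ortho-methoxyaryl ketone, the α-centre may epimerise more slowly than the ketone is reduced (a plain kinetic resolution), or the two α-aryl groups may be discriminated too weakly (low diastereoselectivity). The fallback replaces catalytic induction by substrate control and resolution. It sets out from 6: L-Selectride in THF at −78 °C reduces under Felkin–Anh control to the racemic like alcohol, that is 7 together with its (1S,2S) enantiomer F4. Preparative chromatography on a chiral stationary phase delivers 7, and F4 is returned to 6 by Dess–Martin oxidation for another pass.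

**Step 2.** Oxidative addition and reductive elimination at the di-ortho-substituted bromide may be slow, so that protodebromination and catalyst decay win. The fallback reverses the roles so that the hindered ring is already in the ketone and the bromide is unhindered. It sets out from 1: acylation with 2-(2-fluoro-6-methoxyphenyl)acetic acid in polyphosphoric acid gives 1-(2,4-dimethoxyphenyl)-2-(2-fluoro-6-methoxyphenyl)ethan-1-one F5. Palladium-catalysed α-arylation of F5 with 1-bromo-3,5-dimethoxybenzene then arrives at 6.

**Step 13.** Material may be lost after the ethers are cleaved, through acid-mediated opening of the benzylic C–O bonds with intermolecular capture and through air oxidation of the free nonaphenol on silica. The fallback changes the isolation and not the cleavage. It sets out from 25: the crude product of the BBr3 reaction is acetylated (Ac2O, pyridine) to the nona-acetate of the target F6, which is purified as a stable neutral compound. Methanolysis with K2CO3 in degassed MeOH then releases 26.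

## Further compounds

F1 | step 12 | 1-{[(2R,3R)-2-(2,4-dimethoxyphenyl)-3-(3,5-dimethoxyphenyl)-4-methoxy-2,3-dihydro-1-benzofuran-7-yl]methyl}thiolan-1-ium tetrafluoroborate | C1CC[S+](C1)Cc1ccc(OC)c2c1O[C@@H](c1ccc(OC)cc1OC)[C@@H]2c1cc(OC)cc(OC)c1.F[B-](F)(F)F
F2 | step 12 | (2S,3S,2'R,3'R) diastereomer of 25 | COc1ccc(/C=C/c2cc(OC)c3c(c2)O[C@H](c2ccc(OC)c4c2O[C@@H](c2ccc(OC)cc2OC)[C@@H]4c2cc(OC)cc(OC)c2)[C@H]3c2cc(OC)cc(OC)c2)cc1
F3 | step 4 | 3-[(1R,2R)-2-(2,4-dimethoxyphenyl)-1-(3,5-dimethoxyphenyl)-2-hydroxyethyl]-2-fluoro-4-methoxybenzaldehyde | O[C@@H](c1ccc(OC)cc1OC)[C@@H](c1c(F)c(C=O)ccc1OC)c1cc(OC)cc(OC)c1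
F4 | step 3 | (1S,2S)-1-(2,4-dimethoxyphenyl)-2-(3,5-dimethoxyphenyl)-2-(2-fluoro-6-methoxyphenyl)ethan-1-ol (enantiomer of 7) | O[C@H](c1ccc(OC)cc1OC)[C@H](c1c(F)cccc1OC)c1cc(OC)cc(OC)c1
F5 | step 2 | 1-(2,4-dimethoxyphenyl)-2-(2-fluoro-6-methoxyphenyl)ethan-1-one | COc1ccc(C(=O)Cc2c(F)cccc2OC)c(OC)c1
F6 | step 13 | nona-O-acetate of the target, (2R,3R,2'R,3'R) | CC(=O)Oc1ccc(/C=C/c2cc(OC(C)=O)c3c(c2)O[C@@H](c2ccc(OC(C)=O)c4c2O[C@@H](c2ccc(OC(C)=O)cc2OC(C)=O)[C@@H]4c2cc(OC(C)=O)cc(OC(C)=O)c2)[C@@H]3c2cc(OC(C)=O)cc(OC(C)=O)c2)cc1
A1 | alternative 1 | (E)-1-diazo-4-[6-bromo-3-(3,5-dimethoxyphenyl)-4-methoxy-2,3-dihydro-1-benzofuran-2-yl]but-3-en-2-one, trans ring B with the target's sense at C2 and C3 | [N-]=[N+]=CC(=O)/C=C/[C@@H]1Oc2cc(Br)cc(OC)c2[C@H]1c1cc(OC)cc(OC)c1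
A2 | alternative 1 | 4-(tert-butyldimethylsilyloxy)-4-(2,4-dimethoxyphenyl)-3-(3,5-dimethoxyphenyl)-1-(triisopropylsilyloxy)but-1-yne, with the target's sense at C3' and C2' | CC(C)[Si](C(C)C)(C(C)C)OC#C[C@@H](c1cc(OC)cc(OC)c1)[C@@H](O[Si](C)(C)C(C)(C)C)c1ccc(OC)cc1OC
A3 | alternative 1 | ring C phenol carrying ring B on C7', the C3'/C2' chain on C3a' and a triisopropylsilyl ether on C4' | Brc1cc(OC)c2c(c1)O[C@@H](c1ccc(O[Si](C(C)C)(C(C)C)C(C)C)c([C@@H](c3cc(OC)cc(OC)c3)[C@@H](O[Si](C)(C)C(C)(C)C)c3ccc(OC)cc3OC)c1O)[C@@H]2c1cc(OC)cc(OC)c1
A4 | alternative 2 | diyne with an ethynyl ether on O1 and a pinacol alkynylboronate on C3, carrying the ring C/D unit on C2 | C#CO[C@@H](c1ccc(OC)c2c1O[C@@H](c1ccc(OC)cc1OC)[C@@H]2c1cc(OC)cc(OC)c1)[C@@H](C#CB1OC(C)(C)C(C)(C)O1)c1cc(OC)cc(OC)c1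
A5 | alternative 2 | 1-[(E)-but-1-en-3-yn-1-yl]-4-methoxybenzene | C#C/C=C/c1ccc(OC)cc1
A6 | alternative 2 | octa-O-methyl target with a pinacol boronate in place of the ring A hydroxyl | COc1ccc(/C=C/c2cc(B3OC(C)(C)C(C)(C)O3)c3c(c2)O[C@@H](c2ccc(OC)c4c2O[C@@H](c2ccc(OC)cc2OC)[C@@H]4c2cc(OC)cc(OC)c2)[C@@H]3c2cc(OC)cc(OC)c2)cc1
A7 | alternative 3 | nona-O-methyl ether of the target (same compound as 25) | COc1ccc(/C=C/c2cc(OC)c3c(c2)O[C@@H](c2ccc(OC)c4c2O[C@@H](c2ccc(OC)cc2OC)[C@@H]4c2cc(OC)cc(OC)c2)[C@@H]3c2cc(OC)cc(OC)c2)cc1
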